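- Blue and amber differ in their charge of first end groups, and the length asked for is a count of ends.

all flasks: second end groups 0.171 M
- zeta: first end groups 0.24 M; one-sided end groups 9 mM; run made earlier
- eta: first end groups 1.1 M; one-sided end groups 9 mM; run made earlier
- blue: first end groups 0.18 M; one-sided end groups 9.00 mM; time 1.5 h
- amber: first end groups 0.80 M; one-sided end groups 9.00 mM; time 1.5 h

| run | time / min | links / % | first end groups / % |
|---|---|---|---|
| zeta | 5.00 | 11 | 86 |
| zeta | 15.0 | 24 | 71 |
| zeta | 25.0 | 33 | 63 |
| zeta | 40.0 | 40 | 56 |
| zeta | 50.0 | 44 | 55 |
| zeta | 80.0 | 52 | 45 |
| zeta | 90.0 | 54 | 46 |
| eta | 12.0 | 11 | 88 |
| eta | 25.0 | 14 | 87 |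
| eta | 40.0 | 14 | 80 |
| eta | 50.0 | 13 | 82 |
| eta | 60.0 | 19 | 85 |
| eta | 80.0 | 15 | 81 |
| eta | 90.0 | 16 | 85 |

(standard deviation of a reading: 1.5 percentage points)

- each monomer carries two end groups and one-sided end groups one, which caps an end: a chain counts once for every two ends that are left, dead ends included; the units are half of the end groups of the two monomers charged
- on the list of suspects stand: first end groups + second end groups <-> links; first end groups + one-sided end groups -> capped ends

1. which of the two ends with the longer chains by the average number of monomer units in a chain (unreacted monomers counted as chains of one) ("neither" if they lie within 10 %) (blue / amber / neither)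
2. average number of monomer units in a chain (unreacted monomers counted as chains of one) at the end, blue
3. average number of monomer units in a chain (unreacted monomers counted as chains of one) at the end, amber

- Each link removes two ends, while capped ends stay in the count as dead ends. The length is therefore the end groups charged over those not joined in links.
- Each link also uses one second end group. On a scale where the first charge is 1, let r be the second charge and f the fraction of second end groups left unlinked. The length is then (1 + r)/(1 − r + 2rf).
- Here f is the correction, and r carries the main term. Amber has r = 0.214, so f at zero gives 1.54: the ceiling length, the chain length if no second end group stays unlinked. Second end groups are amber's limiting reagent for links.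
- Eta gives a first reading of the size of f. From 40.0 min on, its links average 99.1 % of its second charge. Each reading scatters by 1.5 percentage points of the first charge, and eta's first charge is 6.43 times its second, so this average is a rough reading. Amber holds 0.80 M of first end groups against eta's 1.1 M, so its f may stand somewhat higher, but this reckoning still puts amber just under its ceiling.
- Blue has r = 0.950 and a ceiling of 39.0, so its length depends on how far linking gets. To pass amber's ceiling, blue needs links at 34.3 % of its first charge.
- Zeta's links read 33 % of its first charge at 25.0 min. Blue has 75.0 % of zeta's first end groups but 3.60 times that time, so this reckoning expects blue to be longer.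
- The forecast says blue, with 2.4 for blue and 1.5 for amber. Its ground for amber is “excess first ends, equilibrated by 90 min”.
- The flasks give blue: 2.50 for blue and 1.51 for amber.

    first end groups + second end groups ⇌ links (K = 42.0 M⁻¹, k = 0.00240 M⁻¹ s⁻¹)
    first end groups + one-sided end groups → capped ends (k = 0.0470 M⁻¹ s⁻¹)

- The difference in first end groups is the main reason for the gap: amber without that difference gives 2.50 in place of 1.51. Amber stands below its ceiling of 1.54 by the correction from its 3.7 % of second end groups left unlinked. The neighbour flask with 0.48 M of first end groups has a ceiling of 2.11, and with 7.8 % of its second end groups left unlinked it stands at 1.94.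

The data were generated by integration with made-up constants; scatter was added.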